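Plakortolide L is cut at both C–O bonds of the O1–O2 bridge of its 1,2-dioxane ring. C3 is at the aldehyde oxidation level and the fully substituted C6 can be the tertiary carbon of a 2,2-disubstituted oxirane, so one molecule of H2O2 can stitch the two: it adds to the C3 aldehyde and opens the oxirane at C6 with inversion, closing the dioxane and setting C6 in one operation. The precursor is an α-triethylsilyloxy aldehyde with no α-hydrogen (C4 from (R)-2-methylglycidol) carrying a Sharpless-derived (R)-oxirane at C6 with the 12-phenyldodecyl chain. The γ-lactone is then annulated on C3–C4 and the oxirane-derived CH2OH is reduced to the C6 methyl.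

Key step: step 10

Remark: atoms carry the 1,2-dioxane numbering throughout (O1, O2, C3 = peroxy methine, C4 = lactone carbinol carbon, C5, C6); in this numbering the target is (3S,4S,6S), and H2O2 is used as a dried ethereal solution.

Step 1
Reactants: 1 2-bromoprop-2-en-1-ol
Product: 2 2-bromo-3-[(4-methoxybenzyl)oxy]prop-1-ene
Conditions: NaH, PMBCl, n-Bu4NI (cat.), THF/DMF, 0 °C → rt
Reagents that add atoms: 4-methoxybenzyl chloride, COc1ccc(CCl)cc1
Why: Williamson etherification of the primary alkoxide; the vinyl bromide is inert to NaH at this temperature and no stereocentre is involved.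

Step 2
Reactants: 2 2-bromo-3-[(4-methoxybenzyl)oxy]prop-1-ene; 3 (R)-2-methylglycidol
Product: 6 (2S)-4-{[(4-methoxybenzyl)oxy]methyl}-2-methylpent-4-ene-1,2-diol, via vinyllithium 4 (not isolated), via vinylmagnesium bromide 5 (not isolated)
Conditions: 2 (2 equiv), t-BuLi (4 equiv), Et2O, −78 °C; MgBr2·OEt2; CuI (0.2 equiv); lithium alkoxide of 3 (from 3 and n-BuLi, THF, −78 °C), −78 → −20 °C; aq NH4Cl
Reagents that add atoms: none
Why: Bromine–lithium exchange and transmetalation give a 2-propenyl Grignard reagent whose copper-catalysed SN2 opening of the oxirane takes place at the unsubstituted ring carbon, so the C4 carbinol centre of 3 is carried over unchanged (no bond to it is broken, and the Payne rearrangement of a 2-substituted glycidol returns the same enantiomer).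

Step 3
Reactants: 6 (2S)-4-{[(4-methoxybenzyl)oxy]methyl}-2-methylpent-4-ene-1,2-diol
Product: 7 (2S)-4-{[(4-methoxybenzyl)oxy]methyl}-2-methyl-1,2-bis(triethylsilyloxy)pent-4-ene
Conditions: TESOTf (2.4 equiv), 2,6-lutidine, CH2Cl2, −78 → 0 °C
Reagents that add atoms: triethylsilyl trifluoromethanesulfonate, CC[Si](CC)(CC)OS(=O)(=O)C(F)(F)F
Why: Silyl triflate with a hindered pyridine base is forcing enough to silylate the tertiary carbinol as well as the primary one, and the PMB ether and the alkene are untouched.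

Step 4
Reactants: 7 (2S)-4-{[(4-methoxybenzyl)oxy]methyl}-2-methyl-1,2-bis(triethylsilyloxy)pent-4-ene
Product: 8 (4S)-4-methyl-2-methylidene-4,5-bis(triethylsilyloxy)pentan-1-ol
Conditions: DDQ (1.3 equiv), CH2Cl2/pH 7 buffer, 0 °C
Reagents that add atoms: none
Why: Oxidative cleavage of the PMB ether by DDQ under buffered conditions frees only the allylic alcohol and leaves both silyl ethers in place.

Step 5
Reactants: 8 (4S)-4-methyl-2-methylidene-4,5-bis(triethylsilyloxy)pentan-1-ol
Product: 10 {(2S)-2-[(2S)-2-methyl-2,3-bis(triethylsilyloxy)propyl]oxiran-2-yl}methyl 4-methylbenzenesulfonate, via epoxy alcohol 9 (not isolated)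
Conditions: Ti(Oi-Pr)4 (10 mol %), D-(−)-DIPT (12 mol %), t-BuOOH, 4 Å MS, CH2Cl2, −20 °C; P(OMe)3; then Et3N, DMAP (cat.), TsCl, −10 °C
Reagents that add atoms: tert-butyl hydroperoxide, CC(C)(C)OO; 4-toluenesulfonyl chloride, Cc1ccc(cc1)S(Cl)(=O)=O
Why: Sharpless asymmetric epoxidation of a 2-substituted allylic alcohol under reagent control, D-(−)-tartrate delivering oxygen in the sense that turns methallyl alcohol into (R)-2-methylglycidol and so giving the (R)-epoxy alcohol that fixes the later C6 centre, with in situ tosylation trapping the sensitive 2,2-disubstituted epoxy alcohol.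

Step 6
Reactants: 11 11-phenylundecanoic acid
Product: 12 11-phenylundecan-1-ol
Conditions: LiAlH4, THF, 0 °C → rt
Reagents that add atoms: none
Why: Standard hydride reduction of a carboxylic acid to the primary alcohol.

Step 7
Reactants: 12 11-phenylundecan-1-ol
Product: 13 (11-bromoundecyl)benzene
Conditions: CBr4, PPh3, CH2Cl2, 0 °C
Reagents that add atoms: carbon tetrabromide, BrC(Br)(Br)Br
Why: Appel bromination of an unhindered primary alcohol.

Step 8
Reactants: 10 {(2S)-2-[(2S)-2-methyl-2,3-bis(triethylsilyloxy)propyl]oxiran-2-yl}methyl 4-methylbenzenesulfonate; 13 (11-bromoundecyl)benzene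
Product: 16 (2R)-2-[(2S)-2-methyl-2,3-bis(triethylsilyloxy)propyl]-2-(12-phenyldodecyl)oxirane, via Grignard reagent 14 (not isolated), via tosyloxy alkoxide 15 (not isolated)
Conditions: 13, Mg, THF; CuI (10 mol %), 10, THF, −40 → −10 °C; t-BuOH (quench of excess Grignard reagent); KOt-Bu, 0 °C → rt
Reagents that add atoms: none
Why: Copper-catalysed Grignard opening of the oxirane at its CH2 (the neopentyl tosylate is not displaced) followed by Williamson closure of the tertiary alkoxide onto CH2OTs transposes the oxirane and installs the chain without breaking any bond to the quaternary carbon, so its configuration is retained and only the descriptor changes.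

Step 9
Reactants: 16 (2R)-2-[(2S)-2-methyl-2,3-bis(triethylsilyloxy)propyl]-2-(12-phenyldodecyl)oxirane
Product: 17 (2S)-2-methyl-3-[(2R)-2-(12-phenyldodecyl)oxiran-2-yl]-2-(triethylsilyloxy)propanal
Conditions: (COCl)2, DMSO, CH2Cl2, −78 → −40 °C; Et3N, −78 °C → rt
Reagents that add atoms: none
Why: Under Swern conditions the chlorosulfonium salt cleaves the primary triethylsilyl ether selectively and the resulting alkoxysulfonium ion collapses to the aldehyde, while the tertiary silyl ether and the oxirane survive and the aldehyde, lacking an α-hydrogen, cannot epimerise.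

Step 10
Reactants: 17 (2S)-2-methyl-3-[(2R)-2-(12-phenyldodecyl)oxiran-2-yl]-2-(triethylsilyloxy)propanal
Product: 19 (4S,6S)-6-(hydroxymethyl)-4-methyl-6-(12-phenyldodecyl)-4-(triethylsilyloxy)-1,2-dioxan-3-ol (both C3 anomers), via hydroperoxy hemiacetal 18 (not isolated)
Conditions: H2O2 (dry ethereal solution, 4 equiv), Et2O, 0 °C, 15 min; then phosphomolybdic acid (5 mol %), 0 °C → rt
Reagents that add atoms: hydrogen peroxide, OO
Why: H2O2 adds reversibly to the C3 aldehyde to give hydroperoxy hemiacetal 18, whose terminal peroxy oxygen attacks the acid-activated oxirane at tertiary C6 anti to the breaking C6–O bond, so that C3–O and C6–O are both formed and the oxirane CH2 is released as CH2OH (the same product results if H2O2 opens the oxirane first and the hydroperoxide then adds to the aldehyde). The closest known reactions are the molybdenum-acid-catalysed perhydrolysis of 2,2-disubstituted oxiranes at the tertiary carbon and the closure of δ-hydroperoxy carbonyl compounds to 1,2-dioxan-3-ols. The 1,2-dioxane closes in a 6-exo-tet mode, whereas attack at the oxirane CH2 would be 7-endo. The new stereocentre C6 is fixed by the oxirane configuration alone through inversion, the (R)-oxirane giving (6S) independently of C4, and C3 forms as both anomers, which is harmless because C3 is ionised later. The step needs peroxide attack at C6 instead of capture by the hemiacetal hydroxyl or carbonyl oxygen (5-exo) and inversion instead of ionisation; the charge bias of the protonated 2,2-disubstituted oxirane, the ring-size preference, pre-formation of the perhydrate with excess H2O2, the low temperature, the absence of an α-hydrogen and the non-participating silyl ether should secure this.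

Step 11
Reactants: 19 (4S,6S)-6-(hydroxymethyl)-4-methyl-6-(12-phenyldodecyl)-4-(triethylsilyloxy)-1,2-dioxan-3-ol
Product: 20 (4S,6S)-6-(hydroxymethyl)-3-methoxy-4-methyl-6-(12-phenyldodecyl)-4-(triethylsilyloxy)-1,2-dioxane (both C3 anomers)
Conditions: PPTS (cat.), MeOH, 3 Å MS, rt
Reagents that add atoms: methanol, CO
Why: Acid-catalysed exchange of the anomeric hydroxyl for methoxyl through the peroxycarbenium ion converts the hemiacetal into a peroxyacetal that no longer opens to a hydroperoxy aldehyde, and in methanol as solvent the methyl acetal should prevail over an internal acetal with the C6 CH2OH.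

Step 12
Reactants: 20 (4S,6S)-6-(hydroxymethyl)-3-methoxy-4-methyl-6-(12-phenyldodecyl)-4-(triethylsilyloxy)-1,2-dioxane
Product: 22 (4S,6S)-6-(iodomethyl)-3-methoxy-4-methyl-6-(12-phenyldodecyl)-4-(triethylsilyloxy)-1,2-dioxane, via primary triflate 21 (not isolated)
Conditions: Tf2O, pyridine, CH2Cl2, −40 °C; then n-Bu4NI, rt
Reagents that add atoms: tetrabutylammonium iodide, CCCC[N+](CCCC)(CCCC)CCCC.[I-]
Why: The neopentyl, β-oxygenated primary alcohol needs the triflate as leaving group for SN2 displacement by iodide at room temperature, and the phosphine-free conditions keep P(III) reagents away from the O–O bond.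

Step 13
Reactants: 22 (4S,6S)-6-(iodomethyl)-3-methoxy-4-methyl-6-(12-phenyldodecyl)-4-(triethylsilyloxy)-1,2-dioxane
Product: 23 (4S,6S)-3-methoxy-4,6-dimethyl-6-(12-phenyldodecyl)-4-(triethylsilyloxy)-1,2-dioxane
Conditions: n-Bu3SnH (2 equiv, ≥0.5 M), Et3B (0.2 equiv), air, toluene, 0 °C
Reagents that add atoms: none
Why: Radical-chain deiodination, a known way to turn iodomethyl cyclic peroxides into methyl ones, in which the high stannane concentration and low temperature let hydrogen transfer to the primary radical outrun its 3-exo attack on the O–O bond; no bond to C6 is broken, so its configuration is kept.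

Step 14
Reactants: 23 (4S,6S)-3-methoxy-4,6-dimethyl-6-(12-phenyldodecyl)-4-(triethylsilyloxy)-1,2-dioxane
Product: 24 methyl [(3S,4S,6S)-4,6-dimethyl-6-(12-phenyldodecyl)-4-(triethylsilyloxy)-1,2-dioxan-3-yl]acetate
Conditions: CH2=C(OMe)OTBS (3 equiv), TMSOTf (0.5 equiv), CH2Cl2, −78 °C
Reagents that add atoms: 1-(tert-butyldimethylsilyloxy)-1-methoxyethene, C=C(OC)O[Si](C)(C)C(C)(C)C
Why: TMSOTf ionises the peroxyacetal to a cyclic peroxycarbenium ion that is captured by the silyl ketene acetal (Mukaiyama-type addition, a known substitution of 3-alkoxy-1,2-dioxanes and 1,2-dioxolanes), and C3 should be set by 1,2-induction from C4: as in 2-alkoxy-substituted six-membered oxocarbenium ions the C4 silyloxy group prefers the pseudoequatorial and the C4 methyl the pseudoaxial position of the half-chair, so the nucleophile enters axially anti to the methyl group and the new C3–C bond lies cis to C4–O (3S).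

Step 15
Reactants: 24 methyl [(3S,4S,6S)-4,6-dimethyl-6-(12-phenyldodecyl)-4-(triethylsilyloxy)-1,2-dioxan-3-yl]acetate
Product: 26 plakortolide L, via hydroxy ester 25 (not isolated)
Conditions: 48% aq HF, MeCN, 0 °C → rt
Reagents that add atoms: none
Why: HF cleaves the tertiary triethylsilyl ether without harming the peroxide, and the freed C4 hydroxyl, cis to the C3 acetate arm, closes the γ-lactone by acid-catalysed transesterification without touching any stereocentre.

Compound list
1 | 2-bromoprop-2-en-1-ol | OCC(Br)=C | starting material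
2 | 2-bromo-3-[(4-methoxybenzyl)oxy]prop-1-ene | C=C(Br)COCc1ccc(OC)cc1 | intermediate
3 | (R)-2-methylglycidol | C1[C@](CO)(C)O1 | starting material
4 | {3-[(4-methoxybenzyl)oxy]prop-1-en-2-yl}lithium | [Li]C(=C)COCc1ccc(OC)cc1 | intermediate
5 | {3-[(4-methoxybenzyl)oxy]prop-1-en-2-yl}magnesium bromide | Br[Mg]C(=C)COCc1ccc(OC)cc1 | intermediate
6 | (2S)-4-{[(4-methoxybenzyl)oxy]methyl}-2-methylpent-4-ene-1,2-diol | OC[C@@](C)(O)CC(=C)COCc1ccc(OC)cc1 | intermediate
7 | (2S)-4-{[(4-methoxybenzyl)oxy]methyl}-2-methyl-1,2-bis(triethylsilyloxy)pent-4-ene | CC[Si](CC)(CC)OC[C@@](C)(O[Si](CC)(CC)CC)CC(=C)COCc1ccc(OC)cc1 | intermediate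
8 | (4S)-4-methyl-2-methylidene-4,5-bis(triethylsilyloxy)pentan-1-ol | CC[Si](CC)(CC)OC[C@@](C)(O[Si](CC)(CC)CC)CC(=C)CO | intermediate
9 | {(2R)-2-[(2S)-2-methyl-2,3-bis(triethylsilyloxy)propyl]oxiran-2-yl}methanol | CC[Si](CC)(CC)OC[C@@](C)(O[Si](CC)(CC)CC)C[C@@]1(CO)CO1 | intermediate
10 | {(2S)-2-[(2S)-2-methyl-2,3-bis(triethylsilyloxy)propyl]oxiran-2-yl}methyl 4-methylbenzenesulfonate | CC[Si](CC)(CC)OC[C@@](C)(O[Si](CC)(CC)CC)C[C@@]1(COS(=O)(=O)c2ccc(C)cc2)CO1 | intermediate
11 | 11-phenylundecanoic acid | OC(=O)CCCCCCCCCCc1ccccc1 | starting material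
12 | 11-phenylundecan-1-ol | OCCCCCCCCCCCc1ccccc1 | intermediate
13 | (11-bromoundecyl)benzene | BrCCCCCCCCCCCc1ccccc1 | intermediate
14 | (11-phenylundecyl)magnesium bromide | Br[Mg]CCCCCCCCCCCc1ccccc1 | intermediate
15 | bromomagnesium alkoxide of (2R)-2-hydroxy-2-[(2S)-2-methyl-2,3-bis(triethylsilyloxy)propyl]-14-phenyltetradecyl 4-methylbenzenesulfonate | CC[Si](CC)(CC)OC[C@@](C)(O[Si](CC)(CC)CC)C[C@](O[Mg]Br)(CCCCCCCCCCCCc1ccccc1)COS(=O)(=O)c1ccc(C)cc1 | intermediate
16 | (2R)-2-[(2S)-2-methyl-2,3-bis(triethylsilyloxy)propyl]-2-(12-phenyldodecyl)oxirane | CC[Si](CC)(CC)OC[C@@](C)(O[Si](CC)(CC)CC)C[C@]1(CCCCCCCCCCCCc2ccccc2)CO1 | intermediate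
17 | (2S)-2-methyl-3-[(2R)-2-(12-phenyldodecyl)oxiran-2-yl]-2-(triethylsilyloxy)propanal | O=C[C@@](C)(O[Si](CC)(CC)CC)C[C@]1(CCCCCCCCCCCCc2ccccc2)CO1 | intermediate
18 | (2S)-1-hydroperoxy-2-methyl-3-[(2R)-2-(12-phenyldodecyl)oxiran-2-yl]-2-(triethylsilyloxy)propan-1-ol (C1 epimers) | OOC(O)[C@@](C)(O[Si](CC)(CC)CC)C[C@]1(CCCCCCCCCCCCc2ccccc2)CO1 | intermediate
19 | (4S,6S)-6-(hydroxymethyl)-4-methyl-6-(12-phenyldodecyl)-4-(triethylsilyloxy)-1,2-dioxan-3-ol (C3 anomers) | OC[C@]1(CCCCCCCCCCCCc2ccccc2)C[C@](C)(O[Si](CC)(CC)CC)C(O)OO1 | intermediate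
20 | (4S,6S)-6-(hydroxymethyl)-3-methoxy-4-methyl-6-(12-phenyldodecyl)-4-(triethylsilyloxy)-1,2-dioxane (C3 anomers) | OC[C@]1(CCCCCCCCCCCCc2ccccc2)C[C@](C)(O[Si](CC)(CC)CC)C(OC)OO1 | intermediate
21 | [(4S,6S)-3-methoxy-4-methyl-6-(12-phenyldodecyl)-4-(triethylsilyloxy)-1,2-dioxan-6-yl]methyl trifluoromethanesulfonate | FC(F)(F)S(=O)(=O)OC[C@]1(CCCCCCCCCCCCc2ccccc2)C[C@](C)(O[Si](CC)(CC)CC)C(OC)OO1 | intermediate
22 | (4S,6S)-6-(iodomethyl)-3-methoxy-4-methyl-6-(12-phenyldodecyl)-4-(triethylsilyloxy)-1,2-dioxane | IC[C@]1(CCCCCCCCCCCCc2ccccc2)C[C@](C)(O[Si](CC)(CC)CC)C(OC)OO1 | intermediate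
23 | (4S,6S)-3-methoxy-4,6-dimethyl-6-(12-phenyldodecyl)-4-(triethylsilyloxy)-1,2-dioxane | C[C@]1(CCCCCCCCCCCCc2ccccc2)C[C@](C)(O[Si](CC)(CC)CC)C(OC)OO1 | intermediate
24 | methyl [(3S,4S,6S)-4,6-dimethyl-6-(12-phenyldodecyl)-4-(triethylsilyloxy)-1,2-dioxan-3-yl]acetate | C[C@]1(CCCCCCCCCCCCc2ccccc2)C[C@](C)(O[Si](CC)(CC)CC)[C@H](CC(=O)OC)OO1 | intermediate
25 | methyl [(3S,4S,6S)-4-hydroxy-4,6-dimethyl-6-(12-phenyldodecyl)-1,2-dioxan-3-yl]acetate | C[C@]1(CCCCCCCCCCCCc2ccccc2)C[C@](C)(O)[C@H](CC(=O)OC)OO1 | intermediate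
26 | plakortolide L, (3S,4S,6S) in dioxane numbering | C[C@]1(CCCCCCCCCCCCc2ccccc2)C[C@]2(C)OC(=O)C[C@@H]2OO1 | target

Total step count: 15. Longest linear sequence: 13 steps (steps 1–5 and 8–15, from 1 to 26).

Steps most likely to fail

Step 10. The activated oxirane may be captured by the hemiacetal hydroxyl or the carbonyl oxygen in a 5-exo closure that leads on to a bicyclic acetal, the oxirane may ionise at C6 with loss of configuration, or the acid may strip the silyl ether. The fallback separates the two C–O bond formations, sets out from 16 and returns at 20. Oxirane 16, which carries no carbonyl group, is opened by ethereal H2O2 with the same catalyst to give (2S,4S)-2-hydroperoxy-4-methyl-2-(12-phenyldodecyl)-4,5-bis(triethylsilyloxy)pentan-1-ol F1. 2,2-Dimethoxypropane and PPTS then tie the hydroperoxide and the neighbouring CH2OH into the 3,3-dimethyl-1,2,4-trioxane F2. Swern conditions convert the primary silyl ether of F2 into the trioxane aldehyde F3. Acidic methanol finally releases the hydroperoxide, which closes onto the aldehyde to give the methyl peroxyacetal 20.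

Step 14. Facial selectivity in the attack on the peroxycarbenium ion may be poor, with entry syn to the C4 methyl group competing. The fallback replaces kinetic facial control by a lactone-gated equilibration, sets out from 23 and returns at 25. The addition is run as before, and the unwanted methyl [(3R,4S,6S)-4,6-dimethyl-6-(12-phenyldodecyl)-4-(triethylsilyloxy)-1,2-dioxan-3-yl]acetate F4 is desilylated with aqueous HF to the trans hydroxy ester F5, which cannot form the cis-fused lactone. Diethylamine in trifluoroethanol, the medium used for hydroperoxide oxa-Michael closures, should open F5 by E1cB loss of the peroxide from C3 to methyl (2E,4S,6S)-6-hydroperoxy-4-hydroxy-4,6-dimethyl-18-phenyloctadec-2-enoate F6. F6 re-closes by 6-exo oxa-Michael addition on either face, and only the (3S) adduct 25 is drained by lactonisation to 26.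

Step 13. The β-peroxyalkyl radical may close onto the O–O bond (3-exo, with ring opening to an epoxide) or the stannyl radical may attack the peroxide. The fallback is polar, sets out from 20 and returns at 23: triflate 21 is formed as in step 12 and displaced directly by hydride with n-Bu4NBH4 in THF, a reagent that leaves dialkyl peroxides intact. This fallback makes no compound outside the list (F0).

Further compounds
F1 | step 10 | (2S,4S)-2-hydroperoxy-4-methyl-2-(12-phenyldodecyl)-4,5-bis(triethylsilyloxy)pentan-1-ol | CC[Si](CC)(CC)OC[C@@](C)(O[Si](CC)(CC)CC)C[C@@](OO)(CCCCCCCCCCCCc1ccccc1)CO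
F2 | step 10 | (6S)-3,3-dimethyl-6-[(2S)-2-methyl-2,3-bis(triethylsilyloxy)propyl]-6-(12-phenyldodecyl)-1,2,4-trioxane | CC[Si](CC)(CC)OC[C@@](C)(O[Si](CC)(CC)CC)C[C@@]1(CCCCCCCCCCCCc2ccccc2)COC(C)(C)OO1
F3 | step 10 | (2S)-3-[(6S)-3,3-dimethyl-6-(12-phenyldodecyl)-1,2,4-trioxan-6-yl]-2-methyl-2-(triethylsilyloxy)propanal | O=C[C@@](C)(O[Si](CC)(CC)CC)C[C@@]1(CCCCCCCCCCCCc2ccccc2)COC(C)(C)OO1
F4 | step 14 | methyl [(3R,4S,6S)-4,6-dimethyl-6-(12-phenyldodecyl)-4-(triethylsilyloxy)-1,2-dioxan-3-yl]acetate | C[C@]1(CCCCCCCCCCCCc2ccccc2)C[C@](C)(O[Si](CC)(CC)CC)[C@@H](CC(=O)OC)OO1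
F5 | step 14 | methyl [(3R,4S,6S)-4-hydroxy-4,6-dimethyl-6-(12-phenyldodecyl)-1,2-dioxan-3-yl]acetate | C[C@]1(CCCCCCCCCCCCc2ccccc2)C[C@](C)(O)[C@@H](CC(=O)OC)OO1
F6 | step 14 | methyl (2E,4S,6S)-6-hydroperoxy-4-hydroxy-4,6-dimethyl-18-phenyloctadec-2-enoate | COC(=O)/C=C/[C@@](C)(O)C[C@](C)(CCCCCCCCCCCCc1ccccc1)OO
F0 | step 13 | none | none
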